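**Plan**

1. Rings and atoms: A/B are the benzo and dihydrofuran rings of the dihydrobenzofuran that carries the 4-hydroxy-3-methoxyphenyl group (O1, C2, C3, C3a–C7a); C/D are the dihydrofuran and benzo rings of the other one (primed atoms). Ring A is a symmetric 5-substituted resorcinol, so either of its oxygens can become O1.
2. Retrosynthetic cuts: the seven O–benzyl bonds; the C3–aryl bond of ring B and the C3'–C6 bond joining the two halves, both as decarboxylative arylations of 3-carboxylic acids; the stilbene C–C bond (Heck); rings B and C each back to the pyranone ring of a flavanone (one ring atom more); the flavanone C2–aryl bonds, back to one chromone 5.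
3. Enabling feature: ring B is a trans-2-aryl-dihydrofuran whose C3a lies between the two ring A oxygens and whose C3 bears a single carbon substituent. That is the product pattern of a 1,2-shift of the aryl carbon from C4 to C3 of a 2-aryl-5-oxychroman-4-one; old C4 stays on C3 as a carboxyl, the handle for the later C3–aryl bond. Ring C/D is the same motif in the mirror-image series.
4. Forward order: 1 → chromone 5 → flavanones 7 and 11 → ring contraction to esters 9 (rings A/B) and 13 (rings C/D) → stilbene on 13 → union at C3' → last aryl group at C3 → debenzylation.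
5. Stereochemistry: C2 and C2' are set by ligand-controlled rhodium-catalysed conjugate addition (antipodal ligands). C3 and C3' are relayed from them by substrate control, first in the anti 1,2-shift (trans ester), then by anti capture of the C3 radical (trans-diaryl).

Key step: step 5

Assumption: the (S)-ligand is taken to deliver the (2S)-flavanone and the (R)-ligand the (2R)-flavanone (if the facial sense is the reverse, the two antipodes are exchanged between steps 4 and 6); 1, 6, 10 and 14 are taken as catalogue compounds.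

**Route**

Step 1
Reactants: 1 1,3-bis(benzyloxy)-5-bromobenzene
Product: 2 1-[2,6-bis(benzyloxy)-4-bromophenyl]ethan-1-one
Conditions: LiN(i-Pr)2, THF, −78 °C; then MeC(O)N(OMe)Me, −78 °C to rt; aq. NH4Cl
Reagents that add atoms: N-methoxy-N-methylacetamide, CC(=O)N(C)OC
Why: Directed ortho-metalation removes the proton between the two benzyloxy groups (most acidic, doubly coordinated), the amide base does not undergo Br/Li exchange at −78 °C, and the aryllithium is acylated once through the chelated tetrahedral adduct (Weinreb ketone synthesis).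

Step 2
Reactants: 2 1-[2,6-bis(benzyloxy)-4-bromophenyl]ethan-1-one
Product: 3 1-[2-(benzyloxy)-4-bromo-6-hydroxyphenyl]ethan-1-one
Conditions: MgBr2·OEt2, toluene/Et2O, reflux; dilute aq. HCl
Reagents that add atoms: none
Why: Chelation-controlled Lewis-acid debenzylation: MgBr2 bound between the ketone oxygen and an ortho ether oxygen delivers bromide to the benzylic carbon, the two ethers are equivalent by symmetry, and the magnesium phenoxide chelate formed should stop cleavage of the second one.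

Step 3
Reactants: 3 1-[2-(benzyloxy)-4-bromo-6-hydroxyphenyl]ethan-1-one
Product: 5 5-(benzyloxy)-7-bromo-4H-chromen-4-one, via enaminone 4 (not isolated)
Conditions: Me2NCH(OMe)2, toluene, 100 °C; then conc. HCl, CH2Cl2, 40 °C
Reagents that add atoms: N,N-dimethylformamide dimethyl acetal, COC(OC)N(C)C
Why: Condensation of the methyl ketone with the amide acetal gives enaminone 4, and acid-promoted conjugate addition of the free phenol with loss of dimethylamine closes the pyranone (standard chromone synthesis); no stereocentre is formed.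

Step 4
Reactants: 5 5-(benzyloxy)-7-bromo-4H-chromen-4-one; 6 [4-(benzyloxy)-3-methoxyphenyl]boronic acid
Product: 7 (2S)-5-(benzyloxy)-2-[4-(benzyloxy)-3-methoxyphenyl]-7-bromo-2,3-dihydro-4H-chromen-4-one
Conditions: Rh(acac)(C2H4)2 (cat.), (S)-MeO-F12-BIPHEP [(S)-2,2'-bis[bis(3,4,5-trifluorophenyl)phosphino]-6,6'-dimethoxy-1,1'-biphenyl] (cat.), toluene/H2O, 60 °C
Reagents that add atoms: none
Why: Hayashi–Miyaura asymmetric conjugate addition: the aryl–rhodium species (monovalent rhodium) adds to C2 of the chromone on the face selected by the C2-symmetric bisphosphine and the rhodium enolate is protonated by water, so the single C2 centre is set by the catalyst; the base-free toluene medium suppresses retro-oxa-Michael racemisation and the aryl bromide is inert to monovalent rhodium.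

Step 5
Reactants: 7 (2S)-5-(benzyloxy)-2-[4-(benzyloxy)-3-methoxyphenyl]-7-bromo-2,3-dihydro-4H-chromen-4-one
Product: 9 methyl (2S,3S)-4-(benzyloxy)-2-[4-(benzyloxy)-3-methoxyphenyl]-6-bromo-2,3-dihydro-1-benzofuran-3-carboxylate, via enol ether 8 (not isolated)
Conditions: PhI(OAc)2, conc. H2SO4, HC(OMe)3, rt; aq. NaHCO3
Reagents that add atoms: trimethyl orthoformate, COC(OC)OC; water, O
Why: Acid-catalysed exchange with HC(OMe)3 converts the C4 ketone into enol ether 8, PhI(OAc)2 (trivalent iodine) adds to C3 on the face anti to the C2 aryl group and methanol adds to C4, giving a trans-2-aryl-3-iodanyl 4,4-dimethoxychroman. The electron-rich ring A carbon C4a, anti-periplanar to the equatorial C3–I bond, then shifts from C4 to C3 with loss of PhI and inversion at C3, and the dimethoxycarbenium ion left at old C4 is hydrolysed to the methyl ester on work-up. The closest known reaction is the trivalent-iodine (or trivalent-thallium) oxidative ring contraction of flavanones to methyl trans-2-aryl-2,3-dihydrobenzofuran-3-carboxylates, a semipinacol-type rearrangement. Ring B is closed by this 1,2-carbon shift (six-membered pyranone contracted to the five-membered ring, C4 extruded as the ester carbon), not by a new C–O bond, so C2–O1 is never broken and the (2S) centre from step 4 is kept. The new C3 centre is controlled by C2: anti iodination followed by inversion places the ester trans to the aryl group, which is also the thermodynamic epimer. The step needs migration of ring A and not of the C2 aryl group (isoflavone pathway) or dehydrogenation to the flavone; the two ortho oxygens on ring A (O1 and the 5-benzyloxy group) raise the migratory aptitude of C4a and the ketal-forming medium favours the shift.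

Step 6
Reactants: 5 5-(benzyloxy)-7-bromo-4H-chromen-4-one; 10 [4-(benzyloxy)phenyl]boronic acid
Product: 11 (2R)-5-(benzyloxy)-2-[4-(benzyloxy)phenyl]-7-bromo-2,3-dihydro-4H-chromen-4-one
Conditions: Rh(acac)(C2H4)2 (cat.), (R)-MeO-F12-BIPHEP (cat.), toluene/H2O, 60 °C
Reagents that add atoms: none
Why: The same Hayashi–Miyaura conjugate addition as in step 4 with the antipodal ligand, so the aryl group should be delivered to the opposite face of C2 and the (2R) centre is set by the catalyst.

Step 7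
Reactants: 11 (2R)-5-(benzyloxy)-2-[4-(benzyloxy)phenyl]-7-bromo-2,3-dihydro-4H-chromen-4-one
Product: 13 methyl (2R,3R)-4-(benzyloxy)-2-[4-(benzyloxy)phenyl]-6-bromo-2,3-dihydro-1-benzofuran-3-carboxylate, via enol ether 12 (not isolated)
Conditions: PhI(OAc)2, conc. H2SO4, HC(OMe)3, rt; aq. NaHCO3
Reagents that add atoms: trimethyl orthoformate, COC(OC)OC; water, O
Why: The same trivalent-iodine oxidative ring contraction as in step 5 in the mirror-image series: anti iodination at C3 and 1,2-shift of the ring D carbon from C4 to C3 should give ring C with the ester trans to the C2' aryl group, C3' being controlled by C2'.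

Step 8
Reactants: 13 methyl (2R,3R)-4-(benzyloxy)-2-[4-(benzyloxy)phenyl]-6-bromo-2,3-dihydro-1-benzofuran-3-carboxylate; 14 1-(benzyloxy)-4-ethenylbenzene
Product: 15 methyl (2R,3R)-4-(benzyloxy)-2-[4-(benzyloxy)phenyl]-6-[(E)-2-[4-(benzyloxy)phenyl]ethenyl]-2,3-dihydro-1-benzofuran-3-carboxylate
Conditions: Pd[P(t-Bu)3]2 (cat.), Cy2NMe, 1,4-dioxane, 70 °C
Reagents that add atoms: none
Why: Mizoroki–Heck reaction: oxidative addition of the aryl bromide to zerovalent palladium, syn insertion of the styrene at its terminal carbon and syn β-hydride elimination should give the (E)-stilbene, and the mild amine base leaves the trans ester untouched.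

Step 9
Reactants: 15 methyl (2R,3R)-4-(benzyloxy)-2-[4-(benzyloxy)phenyl]-6-[(E)-2-[4-(benzyloxy)phenyl]ethenyl]-2,3-dihydro-1-benzofuran-3-carboxylate
Product: 16 (2R,3R)-4-(benzyloxy)-2-[4-(benzyloxy)phenyl]-6-[(E)-2-[4-(benzyloxy)phenyl]ethenyl]-2,3-dihydro-1-benzofuran-3-carboxylic acid
Conditions: Me3SnOH, ClCH2CH2Cl, 80 °C; dilute aq. HCl
Reagents that add atoms: trimethyltin hydroxide, C[Sn](C)(C)O
Why: Me3SnOH cleaves the methyl ester under neutral conditions through a tin carboxylate, which avoids base-mediated epimerisation at C3'; both stereocentres are unaffected.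

Step 10
Reactants: 16 (2R,3R)-4-(benzyloxy)-2-[4-(benzyloxy)phenyl]-6-[(E)-2-[4-(benzyloxy)phenyl]ethenyl]-2,3-dihydro-1-benzofuran-3-carboxylic acid; 9 methyl (2S,3S)-4-(benzyloxy)-2-[4-(benzyloxy)-3-methoxyphenyl]-6-bromo-2,3-dihydro-1-benzofuran-3-carboxylate
Product: 18 methyl (2S,3S)-4-(benzyloxy)-2-[4-(benzyloxy)-3-methoxyphenyl]-6-{(2R,3R)-4-(benzyloxy)-2-[4-(benzyloxy)phenyl]-6-[(E)-2-[4-(benzyloxy)phenyl]ethenyl]-2,3-dihydro-1-benzofuran-3-yl}-2,3-dihydro-1-benzofuran-3-carboxylate, via NHPI ester 17 (not isolated)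
Conditions: N-hydroxyphthalimide, i-PrN=C=N-i-Pr, CH2Cl2, rt; evaporate; then 9, NiBr2·dme (cat.), 4,4'-di-tert-butyl-2,2'-bipyridine, Zn, DMA, rt
Reagents that add atoms: none
Why: Nickel-catalysed reductive decarboxylative cross-electrophile coupling: zerovalent nickel inserts into the C–Br bond of 9, single-electron reduction of redox-active ester 17 releases CO2 and the benzylic C3' radical, and this is captured by the aryl–nickel species on the face anti to the C2' aryl group, so reductive elimination should give the trans-2,3-disubstituted ring C (substrate control from C2'); the methyl ester, the internal stilbene and all centres of 9 are not involved.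

Step 11
Reactants: 18 methyl (2S,3S)-4-(benzyloxy)-2-[4-(benzyloxy)-3-methoxyphenyl]-6-{(2R,3R)-4-(benzyloxy)-2-[4-(benzyloxy)phenyl]-6-[(E)-2-[4-(benzyloxy)phenyl]ethenyl]-2,3-dihydro-1-benzofuran-3-yl}-2,3-dihydro-1-benzofuran-3-carboxylate
Product: 19 (2S,3S)-4-(benzyloxy)-2-[4-(benzyloxy)-3-methoxyphenyl]-6-{(2R,3R)-4-(benzyloxy)-2-[4-(benzyloxy)phenyl]-6-[(E)-2-[4-(benzyloxy)phenyl]ethenyl]-2,3-dihydro-1-benzofuran-3-yl}-2,3-dihydro-1-benzofuran-3-carboxylic acid
Conditions: Me3SnOH, ClCH2CH2Cl, 80 °C; dilute aq. HCl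
Reagents that add atoms: trimethyltin hydroxide, C[Sn](C)(C)O
Why: Neutral Me3SnOH hydrolysis of the only ester, as in step 9, should leave all four stereocentres and the stilbene untouched.

Step 12
Reactants: 19 (2S,3S)-4-(benzyloxy)-2-[4-(benzyloxy)-3-methoxyphenyl]-6-{(2R,3R)-4-(benzyloxy)-2-[4-(benzyloxy)phenyl]-6-[(E)-2-[4-(benzyloxy)phenyl]ethenyl]-2,3-dihydro-1-benzofuran-3-yl}-2,3-dihydro-1-benzofuran-3-carboxylic acid; 1 1,3-bis(benzyloxy)-5-bromobenzene
Product: 21 (2S,3S)-4-(benzyloxy)-2-[4-(benzyloxy)-3-methoxyphenyl]-3-[3,5-bis(benzyloxy)phenyl]-6-{(2R,3R)-4-(benzyloxy)-2-[4-(benzyloxy)phenyl]-6-[(E)-2-[4-(benzyloxy)phenyl]ethenyl]-2,3-dihydro-1-benzofuran-3-yl}-2,3-dihydro-1-benzofuran (hepta-O-benzyl gnetin K), via NHPI ester 20 (not isolated)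
Conditions: N-hydroxyphthalimide, i-PrN=C=N-i-Pr, CH2Cl2, rt; evaporate; then 1 (excess), NiBr2·dme (cat.), 4,4'-di-tert-butyl-2,2'-bipyridine, Zn, DMA, rt
Reagents that add atoms: none
Why: The same nickel-catalysed reductive decarboxylative arylation as in step 10: the C3 radical of ring B is captured by the aryl–nickel species anti to the C2 aryl group, which should give the trans-2,3-diaryl ring B (substrate control from C2) and completes the carbon skeleton.

Step 13
Reactants: 21 hepta-O-benzyl gnetin K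
Product: 22 gnetin K
Conditions: BCl3, C6HMe5, CH2Cl2, −78 °C; MeOH quench
Reagents that add atoms: none
Why: BCl3 cleaves the seven aryl benzyl ethers at −78 °C while pentamethylbenzene traps the benzyl cations (Friedel–Crafts), so the stilbene and the electron-rich rings are not benzylated, the aryl methyl ether survives at this temperature, and the low temperature should suppress acid-induced cyclisation of the stilbene onto ring A.

**Compound list**

1 | 1,3-bis(benzyloxy)-5-bromobenzene | Brc1cc(OCc2ccccc2)cc(OCc2ccccc2)c1 | starting material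
2 | 1-[2,6-bis(benzyloxy)-4-bromophenyl]ethan-1-one | CC(=O)c1c(OCc2ccccc2)cc(Br)cc1OCc1ccccc1 | intermediate
3 | 1-[2-(benzyloxy)-4-bromo-6-hydroxyphenyl]ethan-1-one | CC(=O)c1c(O)cc(Br)cc1OCc1ccccc1 | intermediate
4 | (E)-1-[2-(benzyloxy)-4-bromo-6-hydroxyphenyl]-3-(dimethylamino)prop-2-en-1-one | CN(C)/C=C/C(=O)c1c(O)cc(Br)cc1OCc1ccccc1 | intermediate
5 | 5-(benzyloxy)-7-bromo-4H-chromen-4-one | O=c1ccoc2cc(Br)cc(OCc3ccccc3)c12 | intermediate
6 | [4-(benzyloxy)-3-methoxyphenyl]boronic acid | COc1cc(B(O)O)ccc1OCc1ccccc1 | starting material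
7 | (2S)-5-(benzyloxy)-2-[4-(benzyloxy)-3-methoxyphenyl]-7-bromo-2,3-dihydro-4H-chromen-4-one | COc1cc([C@H]2Oc3cc(Br)cc(OCc4ccccc4)c3C(=O)C2)ccc1OCc1ccccc1 | intermediate
8 | (2S)-5-(benzyloxy)-2-[4-(benzyloxy)-3-methoxyphenyl]-7-bromo-4-methoxy-2H-chromene | COc1cc([C@H]2Oc3cc(Br)cc(OCc4ccccc4)c3C(OC)=C2)ccc1OCc1ccccc1 | intermediate
9 | methyl (2S,3S)-4-(benzyloxy)-2-[4-(benzyloxy)-3-methoxyphenyl]-6-bromo-2,3-dihydro-1-benzofuran-3-carboxylate | COc1cc([C@H]2Oc3cc(Br)cc(OCc4ccccc4)c3[C@@H]2C(=O)OC)ccc1OCc1ccccc1 | intermediate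
10 | [4-(benzyloxy)phenyl]boronic acid | OB(O)c1ccc(OCc2ccccc2)cc1 | starting material
11 | (2R)-5-(benzyloxy)-2-[4-(benzyloxy)phenyl]-7-bromo-2,3-dihydro-4H-chromen-4-one | O=C1C[C@H](c2ccc(OCc3ccccc3)cc2)Oc2cc(Br)cc(OCc3ccccc3)c12 | intermediate
12 | (2R)-5-(benzyloxy)-2-[4-(benzyloxy)phenyl]-7-bromo-4-methoxy-2H-chromene | COC1=C[C@H](c2ccc(OCc3ccccc3)cc2)Oc2cc(Br)cc(OCc3ccccc3)c12 | intermediate
13 | methyl (2R,3R)-4-(benzyloxy)-2-[4-(benzyloxy)phenyl]-6-bromo-2,3-dihydro-1-benzofuran-3-carboxylate | COC(=O)[C@@H]1c2c(OCc3ccccc3)cc(Br)cc2O[C@H]1c1ccc(OCc2ccccc2)cc1 | intermediate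
14 | 1-(benzyloxy)-4-ethenylbenzene | C=Cc1ccc(OCc2ccccc2)cc1 | starting material
15 | methyl (2R,3R)-4-(benzyloxy)-2-[4-(benzyloxy)phenyl]-6-[(E)-2-[4-(benzyloxy)phenyl]ethenyl]-2,3-dihydro-1-benzofuran-3-carboxylate | COC(=O)[C@@H]1c2c(OCc3ccccc3)cc(/C=C/c3ccc(OCc4ccccc4)cc3)cc2O[C@H]1c1ccc(OCc2ccccc2)cc1 | intermediate
16 | (2R,3R)-4-(benzyloxy)-2-[4-(benzyloxy)phenyl]-6-[(E)-2-[4-(benzyloxy)phenyl]ethenyl]-2,3-dihydro-1-benzofuran-3-carboxylic acid | OC(=O)[C@@H]1c2c(OCc3ccccc3)cc(/C=C/c3ccc(OCc4ccccc4)cc3)cc2O[C@H]1c1ccc(OCc2ccccc2)cc1 | intermediate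
17 | 1,3-dioxoisoindolin-2-yl (2R,3R)-4-(benzyloxy)-2-[4-(benzyloxy)phenyl]-6-[(E)-2-[4-(benzyloxy)phenyl]ethenyl]-2,3-dihydro-1-benzofuran-3-carboxylate | O=C(ON1C(=O)c2ccccc2C1=O)[C@@H]1c2c(OCc3ccccc3)cc(/C=C/c3ccc(OCc4ccccc4)cc3)cc2O[C@H]1c1ccc(OCc2ccccc2)cc1 | intermediate
18 | methyl (2S,3S)-4-(benzyloxy)-2-[4-(benzyloxy)-3-methoxyphenyl]-6-{(2R,3R)-4-(benzyloxy)-2-[4-(benzyloxy)phenyl]-6-[(E)-2-[4-(benzyloxy)phenyl]ethenyl]-2,3-dihydro-1-benzofuran-3-yl}-2,3-dihydro-1-benzofuran-3-carboxylate | COc1cc([C@H]2Oc3cc([C@@H]4c5c(OCc6ccccc6)cc(/C=C/c6ccc(OCc7ccccc7)cc6)cc5O[C@H]4c4ccc(OCc5ccccc5)cc4)cc(OCc4ccccc4)c3[C@@H]2C(=O)OC)ccc1OCc1ccccc1 | intermediate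
19 | (2S,3S)-4-(benzyloxy)-2-[4-(benzyloxy)-3-methoxyphenyl]-6-{(2R,3R)-4-(benzyloxy)-2-[4-(benzyloxy)phenyl]-6-[(E)-2-[4-(benzyloxy)phenyl]ethenyl]-2,3-dihydro-1-benzofuran-3-yl}-2,3-dihydro-1-benzofuran-3-carboxylic acid | COc1cc([C@H]2Oc3cc([C@@H]4c5c(OCc6ccccc6)cc(/C=C/c6ccc(OCc7ccccc7)cc6)cc5O[C@H]4c4ccc(OCc5ccccc5)cc4)cc(OCc4ccccc4)c3[C@@H]2C(=O)O)ccc1OCc1ccccc1 | intermediate
20 | 1,3-dioxoisoindolin-2-yl ester of acid 19 | COc1cc([C@H]2Oc3cc([C@@H]4c5c(OCc6ccccc6)cc(/C=C/c6ccc(OCc7ccccc7)cc6)cc5O[C@H]4c4ccc(OCc5ccccc5)cc4)cc(OCc4ccccc4)c3[C@@H]2C(=O)ON2C(=O)c3ccccc3C2=O)ccc1OCc1ccccc1 | intermediate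
21 | hepta-O-benzyl gnetin K, (2S,3S)/(2R,3R) as in step 12 | COc1cc([C@H]2Oc3cc([C@@H]4c5c(OCc6ccccc6)cc(/C=C/c6ccc(OCc7ccccc7)cc6)cc5O[C@H]4c4ccc(OCc5ccccc5)cc4)cc(OCc4ccccc4)c3[C@@H]2c2cc(OCc3ccccc3)cc(OCc3ccccc3)c2)ccc1OCc1ccccc1 | intermediate
22 | gnetin K, (2S,3S)-3-(3,5-dihydroxyphenyl)-2-(4-hydroxy-3-methoxyphenyl)-6-{(2R,3R)-4-hydroxy-2-(4-hydroxyphenyl)-6-[(E)-2-(4-hydroxyphenyl)ethenyl]-2,3-dihydro-1-benzofuran-3-yl}-2,3-dihydro-1-benzofuran-4-ol | COc1cc([C@H]2Oc3cc([C@@H]4c5c(O)cc(/C=C/c6ccc(O)cc6)cc5O[C@H]4c4ccc(O)cc4)cc(O)c3[C@@H]2c2cc(O)cc(O)c2)ccc1O | target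

**Step count and risks**

Total steps: 13. Longest linear sequence: 11 steps (steps 1–3 and 6–13).

Steps most likely to fail:

1. Step 5 (and its twin, step 7). The C2 aryl group may migrate instead of ring A (isoflavone pathway), the flavanone may be dehydrogenated to the flavone, the iodane may attack the benzyloxy-arenes, or 7 may racemise at C2 by acid-induced C2–O1 ionisation before ketalisation. Fallback, from 7 back to 9, by a Wolff ring contraction that uses neither oxidant nor strong acid: 7 is acylated at C3 (LiN(SiMe3)2, THF, −78 °C, then CF3CO2CH2CF3) to (2S)-5-(benzyloxy)-2-[4-(benzyloxy)-3-methoxyphenyl]-7-bromo-3-(trifluoroacetyl)-2,3-dihydro-4H-chromen-4-one F1. Detrifluoroacetylative diazo transfer (MsN3, Et3N, MeCN) should give the 3-diazo ketone (2R)-5-(benzyloxy)-2-[4-(benzyloxy)-3-methoxyphenyl]-7-bromo-3-diazo-2,3-dihydro-4H-chromen-4-one F2, which has the same spatial arrangement at C2 (the descriptor changes by priority only). Irradiation in MeOH should bring about the same C4-to-C3 shift of the ring A carbon through the ketene and give 9 together with its cis epimer methyl (2S,3R)-4-(benzyloxy)-2-[4-(benzyloxy)-3-methoxyphenyl]-6-bromo-2,3-dihydro-1-benzofuran-3-carboxylate F3, and NaOMe in MeOH should equilibrate F3 to the trans ester 9.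

2. Step 10. The hindered benzylic C3' radical may dimerise, be reduced to C3'–H, or open ring C by β-scission of C2'–O1'; oxidative addition of the electron-rich bromide may be slow so that the activated ester is consumed unproductively; capture may show poor facial selectivity. Fallback, from 16 and 9 back to 18, by oxidative rather than reductive radical generation with no activated ester or metal reductant: the free acid 16 and 9 are coupled by metallaphotoredox decarboxylative arylation (Ir[dF(CF3)ppy]2(dtbbpy)PF6, NiCl2·glyme, 4,4'-di-tert-butyl-2,2'-bipyridine, Cs2CO3, DMF, blue light). Energy transfer is expected to give 18 mixed with its (Z)-stilbene isomer F4, and I2 (cat.) in toluene under daylight should return the mixture to (E)-configured 18.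

3. Step 12. Coupling at C3 of ring B, flanked by the 4-benzyloxy group and the C2 aryl group, may be too slow, so that the radical takes up hydrogen or the alkyl–nickel species undergoes β-hydride elimination to the benzofuran. Fallback, from 1 and 20 (here isolated) back to 21, with a preformed nucleophile in place of the second electrophile: 1 is converted (n-BuLi, THF, −78 °C; then ZnCl2) into [3,5-bis(benzyloxy)phenyl]zinc chloride F5, used in excess with 20 under NiCl2·glyme/4,4'-di-tert-butyl-2,2'-bipyridine in THF/DMF at rt (Negishi-type decarboxylative arylation) to give 21.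

Further compounds

F1 | step 5 | (2S)-5-(benzyloxy)-2-[4-(benzyloxy)-3-methoxyphenyl]-7-bromo-3-(trifluoroacetyl)-2,3-dihydro-4H-chromen-4-one (C3 unassigned) | COc1cc([C@H]2Oc3cc(Br)cc(OCc4ccccc4)c3C(=O)C2C(=O)C(F)(F)F)ccc1OCc1ccccc1
F2 | step 5 | (2R)-5-(benzyloxy)-2-[4-(benzyloxy)-3-methoxyphenyl]-7-bromo-3-diazo-2,3-dihydro-4H-chromen-4-one | COc1cc([C@H]2Oc3cc(Br)cc(OCc4ccccc4)c3C(=O)C2=[N+]=[N-])ccc1OCc1ccccc1
F3 | step 5 | methyl (2S,3R)-4-(benzyloxy)-2-[4-(benzyloxy)-3-methoxyphenyl]-6-bromo-2,3-dihydro-1-benzofuran-3-carboxylate | COc1cc([C@H]2Oc3cc(Br)cc(OCc4ccccc4)c3[C@H]2C(=O)OC)ccc1OCc1ccccc1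
F4 | step 10 | (Z)-stilbene isomer of 18 | COc1cc([C@H]2Oc3cc([C@@H]4c5c(OCc6ccccc6)cc(/C=C\c6ccc(OCc7ccccc7)cc6)cc5O[C@H]4c4ccc(OCc5ccccc5)cc4)cc(OCc4ccccc4)c3[C@@H]2C(=O)OC)ccc1OCc1ccccc1
F5 | step 12 | [3,5-bis(benzyloxy)phenyl]zinc chloride | Cl[Zn]c1cc(OCc2ccccc2)cc(OCc2ccccc2)c1
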